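The earlier runs and the new flask are simulated with constants of no real substance, noise included.

1. I chose to read this flask on one clock, substrate charge times time. If every step pairs two molecules, fractions of the charge at equal equivalents lie on one curve of that clock, and summer, spring and the flask all have 0.950 equiv of partner.

| flask | substrate | partner | remark | time |
|---|---|---|---|---|
| summer | 11 mM | 0.95 equiv | run made earlier |  |
| spring | 16 mM | 0.95 equiv | run made earlier |  |
| dusk | 22 mM | 1.9 equiv | run made earlier |  |
| flask | 22 mM | 0.950 equiv |  | 2.0 h |

| run | time / min | target / % |
|---|---|---|
| summer | 1.00 | 8.3 |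
| summer | 2.50 | 15.9 |
| summer | 6.00 | 19.7 |
| summer | 15.0 | 17.6 |
| summer | 30.0 | 13.1 |
| summer | 80.0 | 9.9 |
| spring | 1.00 | 11.5 |
| spring | 2.50 | 18.7 |
| spring | 6.00 | 23.4 |
| spring | 15.0 | 18.6 |
| spring | 30.0 | 11.7 |
| spring | 80.0 | 6.8 |
| dusk | 1.00 | 23.7 |
| dusk | 3.00 | 33.4 |
| dusk | 10.0 | 30.6 |
| dusk | 25.0 | 22.8 |
| dusk | 80.0 | 16.9 |

(each reading ± 1 percentage point)

- when, up to 2.0 h, the flask holds most target
- the amount of target, in percent of the substrate charged, at that time
- earliest time at which at least nineteen twentieths of that best amount are there, in min
- latest time at which they still are

- the numbers in the tables scatter by 1 percentage point (one standard deviation)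

2. Spring's highest reading, 23.4% at 6.00 min, stood at a clock of 5.76 M·s, which in the flask comes at 4.36 min. My doubt was that summer's highest reading gives 3.00 min, but the readings are sparse, and I kept spring, whose charge is nearer the flask's.

3. A second doubt: summer's peak reading lay 3.7 percentage points under spring's, against a scatter of 1 point. So the clock may not be exact, and some loss may keep its own time.

4. Dusk has the flask's substrate charge but twice the equivalents of partner, the limiting reagent in the flask. I took the height exponent 0.513, the power of the equivalents that the peak reading follows. I read it from spring and dusk, and dusk also has the larger substrate charge, so the exponent leans on the clock I had just doubted. From dusk it gives 23.4% for the flask, which is spring's reading by construction and so no test.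

5. Spring's neighbouring readings, 18.7% and 18.6%, lie under that height. So I expected the band to open after 1.82 min and shut before 10.9 min.

6. The forecast gave 0.08 h, 25.5%, and a band from 2.9 min to 0.127 h, saying “The peak therefore tracks partner concentration”.

7. The flask gave 22.6% at 4.55 min, with the band from 2.82 min to 7.27 min, and my height stood 0.80 points above it. At 0.0276 h in the flask, substrate + target into side product used target 2.7 times as fast as the forward step to isomer of the product B. So at that moment the paired step took target faster than the first-order step, which keeps its own time.

    substrate + partner → target (k = 11.0 M⁻¹ min⁻¹)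
    substrate + partner → isomer of the product A (k = 5.90 M⁻¹ min⁻¹)
    2 partner → homo dimer (k = 7.10 M⁻¹ min⁻¹)
    substrate + target → side product (k = 6.00 M⁻¹ min⁻¹)
    target ⇌ isomer of the product B (K = 1.10, k = 0.0320 min⁻¹)

8. In the neighbour with 1.60 equiv of partner, the height exponent gives 30.6% from dusk. The neighbour's computed best is 30.7%.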